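What held still in the earlier runs, within the scatter of the readings, was the share of D in all that had become D or G, the selectivity of the branch, while Z, J and the time all moved.

| flask | Z | J | remark | time |
|---|---|---|---|---|
| winter | 0.20 M | 0.95 equiv | run made earlier |  |
| spring | 0.20 M | 1.3 equiv | run made earlier |  |
| autumn | 0.20 M | 2.1 equiv | run made earlier |  |
| north-east | 0.20 M | 0.950 equiv | everything together in a closed stirred flask, run for 6.0 min | 6.0 min |
| north | 0.20 M (fed, over 6.00 min) | 0.950 equiv | a stirred flask in which Z is dosed at a steady rate over 6.00 min without added volume, worked up at 6.0 min | 6.0 min |
| south-west | 0.20 M | 0.950 equiv | one stirred flow tank at steady state, fed with the mixture as stated, mean residence time 6.0 min |  |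
| north-west | 0.20 M | 0.950 equiv (fed, over 6.00 min) | a stirred flask in which J is dosed at a steady rate over 6.00 min without added volume, worked up at 6.0 min | 6.0 min |

| run | time / min | D / % | G / % | Z / % |
|---|---|---|---|---|
| winter | 1.50 | 5 | 15 | 81 |
| winter | 3.00 | 7 | 22 | 71 |
| winter | 5.00 | 6 | 31 | 58 |
| winter | 6.00 | 14 | 33 | 54 |
| spring | 0.833 | 5 | 12 | 85 |
| spring | 2.50 | 11 | 26 | 66 |
| spring | 5.00 | 14 | 41 | 48 |
| spring | 8.00 | 19 | 46 | 35 |
| autumn | 0.500 | 7 | 10 | 85 |
| autumn | 1.33 | 11 | 28 | 67 |
| autumn | 3.00 | 15 | 40 | 42 |
| autumn | 8.00 | 23 | 64 | 19 |

(standard deviation of a reading: 1.5 percentage points)

- the stated concentrations are those of everything mixed, before any reaction; amounts are the same in each set-up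
- the feed brings no volume worth counting
- the earlier runs were made in a closed, stirred flask

- the set-up with the highest share of D in all that became D or G, at the outlet or at the end ("none" if the first two lie within 2 percentage points) (north-east / north / south-west / north-west / none)
- share of D in all that became D or G, at the outlet or at the end, north-east
- share of D in all that became D or G, at the outlet or at the end, north
- share of D in all that became D or G, at the outlet or at the end, south-west
- share of D in all that became D or G, at the outlet or at the end, north-west

The winter and autumn runs looked nearly the same, except that the autumn flask got twice the J. At their last readings, the winter run at 6.00 min still held 54% of its Z charge and the autumn run at 8.00 min held 19%, yet their shares read: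

winter: D/(D+G) = 29.8%

autumn: D/(D+G) = 26.4%

The gap of 3.4 percentage points was about the size of the standard deviation of a reading set against the winter sum of D and G, 3.2 points. So I read the two ends as differing in conversion and not in branching. If D and G both form first order in Z and first order in J, the ratio of their rates contains no concentration, and each fraction of Z converted splits alike. Pooling every reading gave:

s = sum of D / sum of (D+G) = 27.1%

I carried this D share, the fraction of converted Z that ends as D. Dosing and the tank reshape the profiles of Z and J, so I expected them to change the conversion and leave s alone.

The forecast gave 27% for north-east, 27% for north, 27% for south-west and 27% for north-west, and none as best, since “the share does not depend on concentration”.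

The flask gave 26.1%, 26.1%, 26.1% and 26.1% in that order, and none as best.

    Z + J → G (k = 0.650 /M/min)
    J → X (k = 0.0360 /min)
    Z + J → D (k = 0.230 /M/min)

The conversion of J into X changed the north share by nothing. In the north flask at 6.00 min, 71.9% of the Z remained, so s gave:

D = s × (converted fraction) = 7.62%

The flask held 7.34%.

The same north flask read at 25 min had 38.9% of its Z left, so s gave 16.6% of D. The computed flask held 16.0%, a share of 26.1%.

The readings were generated by integration with made-up constants, noise included.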